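A direct plan would close ring C last through the O1–C2 bond. Aroylacetate A1, with O1 masked as a 1,1-dimethylallyl ether, would be condensed with benzaldehyde to benzylidene β-ketoester A2; heat would shift the allyl group to C8 and free phenol A3, which a cinchona thiourea would cyclise before the tert-butyl ester is lost as CO2. Its weakest steps would be the Knoevenagel condensation (a doubly ortho-substituted aroylacetate that may not be heated), the Claisen rearrangement (it would free a phenol beside a strong Michael acceptor near 100 °C, so uncatalysed closure would give racemate) and the making and removal of the ester (four operations for a group absent from the target).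

The route rests on the C2–C1′ disconnection. Ring C is closed first as a flat, achiral pyranone, and the only stereocentre, C2, is the β-carbon of its O1–C2=C3–C4=O enone. The key step, a rhodium-catalysed enantioselective 1,4-addition of phenylboronic acid to the fully substituted chromone, joins ring B and sets C2 in one operation in a neutral medium. Because C2 is not set by an O1–C2 ring closure, no activating ester, no Knoevenagel condensation and no Claisen rearrangement are needed: the C8 side chain and C4 are placed ortho to the single free hydroxyl of a mirror-symmetric phenol, and the prenyl group is completed last by cross-metathesis.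

Key step: step 7

Assumption: the (S)-antipode of the bisphosphine is taken to deliver phenyl to the face of C2 that gives the 2S product, by analogy with the facial sense of rhodium–biaryl bisphosphine additions to cyclohex-2-enone; if a first run showed the opposite sense, the (R)-ligand would be used.

Step 1
Reactants: 1 2-methoxybenzene-1,3-diol (2-methoxyresorcinol)
Product: 2 2-methoxy-1,3-bis(methoxymethoxy)benzene
Conditions: NaH (2.4 equiv), MOMCl (2.4 equiv), DMF, 0 °C → rt
Reagents that add atoms: chloromethyl methyl ether, COCCl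
Why: Double Williamson O-alkylation of the two equivalent phenols gives base-stable MOM ethers that should survive every step up to the acid cleavage in step 8.

Step 2
Reactants: 2 2-methoxy-1,3-bis(methoxymethoxy)benzene
Product: 4 4-methoxy-3,5-bis(methoxymethoxy)phenol, via aryl pinacol boronate 3 (not isolated)
Conditions: [Ir(OMe)(cod)]2 (1.5 mol%), 4,4′-di-tert-butyl-2,2′-bipyridine (3 mol%), B2pin2 (1.0 equiv), THF, 80 °C; then aq. NaOH, 30% H2O2, 0 °C → rt
Reagents that add atoms: hydrogen peroxide, OO; bis(pinacolato)diboron, CC1(C)OB(OC1(C)C)B1OC(C)(C)C(C)(C)O1 (its boron stays only in intermediate 3)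
Why: Sterically governed iridium-catalysed aromatic C–H borylation should take place only at C5, the one C–H without an ortho substituent, and basic peroxide oxidation of the C–B bond in the same flask gives the mirror-symmetric phenol whose single free hydroxyl is the future O1.

Step 3
Reactants: 4 4-methoxy-3,5-bis(methoxymethoxy)phenol; 5 3-bromoprop-1-ene (allyl bromide)
Product: 7 4-methoxy-3,5-bis(methoxymethoxy)-2-(prop-2-en-1-yl)phenol, via sodium phenoxide 6 (not isolated)
Conditions: NaH (1.05 equiv), toluene, 0 °C → rt; then 5 (1.05 equiv), rt → 50 °C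
Reagents that add atoms: none
Why: ortho-C-Alkylation of a sodium phenoxide in a non-polar solvent, where the tight ion pair shields oxygen and the new C–C bond forms at the ortho carbon; the two ortho positions are equivalent and the para position is blocked by the methoxy group, so a single C-allyl phenol can form, with the allyl group on the future C8.

Step 4
Reactants: 7 4-methoxy-3,5-bis(methoxymethoxy)-2-(prop-2-en-1-yl)phenol
Product: 8 2-hydroxy-5-methoxy-4,6-bis(methoxymethoxy)-3-(prop-2-en-1-yl)benzaldehyde
Conditions: MgCl2 (2 equiv), Et3N (4 equiv), (CH2O)n (6 equiv), MeCN, 75 °C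
Reagents that add atoms: paraformaldehyde (as formaldehyde), C=O
Why: Casnati–Skattebøl ortho-formylation, in which the magnesium phenoxide delivers formaldehyde to the only ortho C–H that is left and a second formaldehyde oxidises the hydroxymethyl group by hydride transfer, under non-acidic conditions that spare the MOM ethers; the new carbon is the future C4.

Step 5
Reactants: 8 2-hydroxy-5-methoxy-4,6-bis(methoxymethoxy)-3-(prop-2-en-1-yl)benzaldehyde
Product: 9 1-[2-hydroxy-5-methoxy-4,6-bis(methoxymethoxy)-3-(prop-2-en-1-yl)phenyl]prop-2-yn-1-ol (racemic)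
Conditions: HC≡CMgBr (3 equiv), THF, −20 → 0 °C; aq. NH4Cl
Reagents that add atoms: ethynylmagnesium bromide, C#C[Mg]Br
Why: 1,2-Addition of the alkynyl Grignard reagent to the aldehyde (the first equivalent deprotonates the phenol) brings in C3 and C2; the carbinol centre forms as a racemate and is erased in step 6.

Step 6
Reactants: 9 1-[2-hydroxy-5-methoxy-4,6-bis(methoxymethoxy)-3-(prop-2-en-1-yl)phenyl]prop-2-yn-1-ol
Product: 12 6-methoxy-5,7-bis(methoxymethoxy)-8-(prop-2-en-1-yl)-4H-chromen-4-one, via ynone 10 (not isolated), via enaminone 11 (not isolated)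
Conditions: MnO2 (activated, 15 equiv), CH2Cl2, rt; filtration; then Et2NH (2 equiv), EtOH, rt → 50 °C
Reagents that add atoms: diethylamine, CCNCC (its atoms stay only in intermediate 11)
Why: MnO2 oxidises the benzylic–propargylic alcohol to the ynone, diethylamine adds to it to give the β-amino enone, and the free phenol closes ring C by 6-endo addition–elimination with loss of the amine (the amine route avoids 5-exo closure to an aurone-type product); only O1 can close because O5 and O7 are capped.

Step 7
Reactants: 12 6-methoxy-5,7-bis(methoxymethoxy)-8-(prop-2-en-1-yl)-4H-chromen-4-one; 13 phenylboronic acid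
Product: 14 (2S)-6-methoxy-5,7-bis(methoxymethoxy)-2-phenyl-8-(prop-2-en-1-yl)-2,3-dihydro-4H-chromen-4-one
Conditions: [Rh(OH)((S)-MeO-F12-BIPHEP)]2 (1.5 mol%; MeO-F12-BIPHEP = (6,6′-dimethoxybiphenyl-2,2′-diyl)bis[bis(3,4,5-trifluorophenyl)phosphane]), 13 (3 equiv), toluene/H2O (10:1), 40 °C
Reagents that add atoms: none
Why: Transmetalation of 13 to the hydroxo-rhodium complex gives a phenyl complex of monovalent rhodium, the C2=C3 bond of the chromone inserts into it with phenyl going to the β-carbon C2, and water protonates the resulting oxa-π-allyl rhodium enolate at C3, which releases 14 and returns the hydroxo complex. The closest known reaction type is the Hayashi–Miyaura asymmetric 1,4-addition of arylboronic acids to enones, which is established for chromones with electron-poor biaryl bisphosphine–rhodium catalysts. No ring is closed here: ring C is already present as the pyranone, and the step forms the exocyclic C2–C1′ bond that joins ring B. C2 is set under catalyst control, since the C2-symmetric bisphosphine leaves open only those quadrants in which the planar chromone can bind through one enantioface, and migratory insertion is irreversible. The step needs 1,4- over 1,2-addition and reaction at the enone and not at the allyl group, which the substrate should secure because the carbonyl is shielded by the C5 ether and an unactivated terminal alkene inserts far more slowly than the polarised enone. It also needs the new centre to be kept, which is protected by the base-free medium, in which the flavanone cannot open by retro-oxa-Michael addition, and by the MOM caps on O5 and O7, which prevent a chelating 5-hydroxy-4-keto unit or an acidic 7-hydroxyl from binding rhodium.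

Step 8
Reactants: 14 (2S)-6-methoxy-5,7-bis(methoxymethoxy)-2-phenyl-8-(prop-2-en-1-yl)-2,3-dihydro-4H-chromen-4-one
Product: 15 (2S)-5,7-dihydroxy-6-methoxy-2-phenyl-8-(prop-2-en-1-yl)-2,3-dihydro-4H-chromen-4-one
Conditions: 3 M aq. HCl, MeOH, 45 °C
Reagents that add atoms: none
Why: Acid-catalysed cleavage of the two aryl MOM acetals in methanol; the terminal allyl group cannot form a tertiary cation and should be inert here, and without base the flavanone cannot open by retro-oxa-Michael addition, so C2 should keep its configuration.

Step 9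
Reactants: 15 (2S)-5,7-dihydroxy-6-methoxy-2-phenyl-8-(prop-2-en-1-yl)-2,3-dihydro-4H-chromen-4-one; 16 2-methylbut-2-ene
Product: 17 agrandol [(2S)-5,7-dihydroxy-6-methoxy-8-(3-methylbut-2-en-1-yl)-2-phenyl-2,3-dihydro-4H-chromen-4-one]
Conditions: second-generation Grubbs catalyst RuCl2(=CHPh)(PCy3)(H2IMes) (5 mol%; H2IMes = 1,3-dimesityl-4,5-dihydroimidazol-2-ylidene), 16 (30 equiv), CH2Cl2, 40 °C, sealed tube
Reagents that add atoms: none
Why: Olefin cross-metathesis of the terminal allyl group with 2-methylbut-2-ene should give the trisubstituted prenyl alkene with loss of propene, under neutral conditions that touch neither the free phenols nor C2.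

**Compound list**

1 | 2-methoxybenzene-1,3-diol (2-methoxyresorcinol) | COc1c(O)cccc1O | starting material
2 | 2-methoxy-1,3-bis(methoxymethoxy)benzene | COCOc1cccc(OCOC)c1OC | intermediate
3 | 2-[4-methoxy-3,5-bis(methoxymethoxy)phenyl]-4,4,5,5-tetramethyl-1,3,2-dioxaborolane | COCOc1cc(B2OC(C)(C)C(C)(C)O2)cc(OCOC)c1OC | intermediate
4 | 4-methoxy-3,5-bis(methoxymethoxy)phenol | COCOc1cc(O)cc(OCOC)c1OC | intermediate
5 | 3-bromoprop-1-ene (allyl bromide) | C=CCBr | starting material
6 | sodium 4-methoxy-3,5-bis(methoxymethoxy)phenolate | COCOc1cc([O-])cc(OCOC)c1OC.[Na+] | intermediate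
7 | 4-methoxy-3,5-bis(methoxymethoxy)-2-(prop-2-en-1-yl)phenol | COCOc1cc(O)c(CC=C)c(OCOC)c1OC | intermediate
8 | 2-hydroxy-5-methoxy-4,6-bis(methoxymethoxy)-3-(prop-2-en-1-yl)benzaldehyde | O=Cc1c(O)c(CC=C)c(OCOC)c(OC)c1OCOC | intermediate
9 | 1-[2-hydroxy-5-methoxy-4,6-bis(methoxymethoxy)-3-(prop-2-en-1-yl)phenyl]prop-2-yn-1-ol (racemic) | C#CC(O)c1c(O)c(CC=C)c(OCOC)c(OC)c1OCOC | intermediate
10 | 1-[2-hydroxy-5-methoxy-4,6-bis(methoxymethoxy)-3-(prop-2-en-1-yl)phenyl]prop-2-yn-1-one | C#CC(=O)c1c(O)c(CC=C)c(OCOC)c(OC)c1OCOC | intermediate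
11 | (2E)-3-(diethylamino)-1-[2-hydroxy-5-methoxy-4,6-bis(methoxymethoxy)-3-(prop-2-en-1-yl)phenyl]prop-2-en-1-one | CCN(CC)/C=C/C(=O)c1c(O)c(CC=C)c(OCOC)c(OC)c1OCOC | intermediate
12 | 6-methoxy-5,7-bis(methoxymethoxy)-8-(prop-2-en-1-yl)-4H-chromen-4-one | COCOc1c(OC)c(OCOC)c(CC=C)c2OC=CC(=O)c12 | intermediate
13 | phenylboronic acid | OB(O)c1ccccc1 | starting material
14 | (2S)-6-methoxy-5,7-bis(methoxymethoxy)-2-phenyl-8-(prop-2-en-1-yl)-2,3-dihydro-4H-chromen-4-one | COCOc1c(OC)c(OCOC)c(CC=C)c2c1C(=O)C[C@@H](c1ccccc1)O2 | intermediate
15 | (2S)-5,7-dihydroxy-6-methoxy-2-phenyl-8-(prop-2-en-1-yl)-2,3-dihydro-4H-chromen-4-one | COc1c(O)c(CC=C)c2c(c1O)C(=O)C[C@@H](c1ccccc1)O2 | intermediate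
16 | 2-methylbut-2-ene | CC=C(C)C | starting material
17 | agrandol, (2S)-5,7-dihydroxy-6-methoxy-8-(3-methylbut-2-en-1-yl)-2-phenyl-2,3-dihydro-4H-chromen-4-one | COc1c(O)c(CC=C(C)C)c2c(c1O)C(=O)C[C@@H](c1ccccc1)O2 | target

Total step count: 9. Longest linear sequence: 9 steps (1 → 17).

**Steps most likely to fail**

Step 7 (key step). Insertion of the electron-rich chromone, whose carbonyl is flanked by the C5 ether, may be so slow that protodeboronation of 13 outruns addition, or the two faces of C2 may be told apart poorly. The fallback sets out from 12 and comes back at 14. The more active achiral complex [Rh(OH)(cod)]2 (3 mol%) with 13 in dioxane/H2O at 60 °C would give racemic flavanone F1. Kinetic resolution by asymmetric transfer hydrogenation would follow, with RhCl(C5Me5)(TsDPEN) (TsDPEN = the amido ligand of N-tosyl-1,2-diphenylethane-1,2-diamine) in the antipode that reduces the 2R ketone, HCO2H/Et3N, EtOAc, rt. It would turn the unwanted half into cis-flavan-4-ol F2, which is removed by chromatography, and leave 14, at the cost of half the material.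

Step 3. O-Allylation, twofold C-allylation or attack at the methoxy-bearing para carbon may compete with the single ortho C-allylation. The fallback sets out from 4 and comes back at 7. Iodination with N-iodosuccinimide (1.0 equiv, CH2Cl2, −20 °C) would give 2-iodo-4-methoxy-3,5-bis(methoxymethoxy)phenol F3. Stille coupling with allyltributylstannane (Pd(PPh3)4, a complex of zerovalent palladium, 5 mol%, toluene, 90 °C) would then give 7, with the site of the new C–C bond fixed by the halogen.

Step 6. MnO2 may over-oxidise the electron-rich free phenol, or the terminal ynone may polymerise before the ring closes. The fallback sets out from 8 and comes back at 12. O-Allylation of 8 (allyl bromide, K2CO3, DMF) would give allyl ether F4, addition of ethynylmagnesium bromide would give alcohol F5, and Dess–Martin periodinane would give ynone F6, so that no phenol is exposed to the oxidant. Pd(PPh3)4 (3 mol%) with morpholine (3 equiv) in THF at rt would then remove the O-allyl group, and the freed phenol would close onto the ynone to give 12.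

**Further compounds**

F1 | step 7 | racemic 6-methoxy-5,7-bis(methoxymethoxy)-2-phenyl-8-(prop-2-en-1-yl)-2,3-dihydro-4H-chromen-4-one | COCOc1c(OC)c(OCOC)c(CC=C)c2c1C(=O)CC(c1ccccc1)O2
F2 | step 7 | (2R,4R)-6-methoxy-5,7-bis(methoxymethoxy)-2-phenyl-8-(prop-2-en-1-yl)-3,4-dihydro-2H-chromen-4-ol | COCOc1c(OC)c(OCOC)c(CC=C)c2c1[C@H](O)C[C@H](c1ccccc1)O2
F3 | step 3 | 2-iodo-4-methoxy-3,5-bis(methoxymethoxy)phenol | COCOc1cc(O)c(I)c(OCOC)c1OC
F4 | step 6 | 5-methoxy-4,6-bis(methoxymethoxy)-3-(prop-2-en-1-yl)-2-(prop-2-en-1-yloxy)benzaldehyde | O=Cc1c(OCC=C)c(CC=C)c(OCOC)c(OC)c1OCOC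
F5 | step 6 | 1-[5-methoxy-4,6-bis(methoxymethoxy)-3-(prop-2-en-1-yl)-2-(prop-2-en-1-yloxy)phenyl]prop-2-yn-1-ol | C#CC(O)c1c(OCC=C)c(CC=C)c(OCOC)c(OC)c1OCOC
F6 | step 6 | 1-[5-methoxy-4,6-bis(methoxymethoxy)-3-(prop-2-en-1-yl)-2-(prop-2-en-1-yloxy)phenyl]prop-2-yn-1-one | C#CC(=O)c1c(OCC=C)c(CC=C)c(OCOC)c(OC)c1OCOC
A1 | direct plan | tert-butyl 3-{3-methoxy-2,4-bis(methoxymethoxy)-6-[(2-methylbut-3-en-2-yl)oxy]phenyl}-3-oxopropanoate | CC(C)(C)OC(=O)CC(=O)c1c(OC(C)(C)C=C)cc(OCOC)c(OC)c1OCOC
A2 | direct plan | tert-butyl (2Z)-2-{3-methoxy-2,4-bis(methoxymethoxy)-6-[(2-methylbut-3-en-2-yl)oxy]benzoyl}-3-phenylprop-2-enoate | CC(C)(C)OC(=O)/C(=C\c1ccccc1)C(=O)c1c(OC(C)(C)C=C)cc(OCOC)c(OC)c1OCOC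
A3 | direct plan | tert-butyl (2Z)-2-[2-hydroxy-5-methoxy-4,6-bis(methoxymethoxy)-3-(3-methylbut-2-en-1-yl)benzoyl]-3-phenylprop-2-enoate | CC(C)(C)OC(=O)/C(=C\c1ccccc1)C(=O)c1c(O)c(CC=C(C)C)c(OCOC)c(OC)c1OCOC
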